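**Strategy**

The butyrolactone is disconnected at O1–C2 and C3–C4. Atoms O1–C5–C4 are read as the alkoxide-terminated allyl unit of a π-allylpalladium zwitterion and C2–C3 as an aldoketene that already carries the ring B benzyl group; the vinyl group left on C4 is the masked ring A benzyl. One enantioconvergent, decarboxylative (3+2) annulation of racemic vinylethylene carbonate with this ketene thus closes the lactone, forms both ring bonds and fixes C4 (ligand) and C3 (trans). The ketene is generated salt-free from 3-(4-benzyloxy-3,5-dimethoxyphenyl)propanoyl chloride. Afterwards the vinyl group is cut to a bromomethyl arm, arylated with ring A by nickel catalysis, and the benzyl ether is removed.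

Key step: step 4

The phosphoramidite enantiomer that delivers the 4R lactone is chosen by trial.

**Route**

Step 1
Reactants: 1 syringaldehyde (4-hydroxy-3,5-dimethoxybenzaldehyde)
Product: 2 4-benzyloxy-3,5-dimethoxybenzaldehyde
Conditions: BnBr, K2CO3, DMF, 60 °C
Reagents that add atoms: benzyl bromide, BrCc1ccccc1
Why: Williamson ether synthesis; the phenoxide, the only acidic site, is alkylated by the reactive benzylic bromide.

Step 2
Reactants: 2 4-benzyloxy-3,5-dimethoxybenzaldehyde; 3 Meldrum's acid (2,2-dimethyl-1,3-dioxane-4,6-dione)
Product: 6 3-(4-benzyloxy-3,5-dimethoxyphenyl)propanoic acid, via arylidene Meldrum's acid 4 (not isolated), via benzyl Meldrum's acid 5 (not isolated)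
Conditions: HCO2H/Et3N (5:2), 95–100 °C; then aq. HCl
Reagents that add atoms: water (made in the condensation and taken up again in the ring opening), O
Why: Domino Knoevenagel condensation, conjugate reduction of the arylidene Meldrum's acid by hydride transfer from formate, and hydrolytic decarboxylation should give the saturated acid in one flask without hydrogen gas or palladium, so the benzyl ether is not at risk.

Step 3
Reactants: 6 3-(4-benzyloxy-3,5-dimethoxyphenyl)propanoic acid
Product: 7 3-(4-benzyloxy-3,5-dimethoxyphenyl)propanoyl chloride
Conditions: (COCl)2, DMF (cat.), CH2Cl2, 0 °C → rt; evaporate, use crude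
Reagents that add atoms: oxalyl chloride, O=C(Cl)C(=O)Cl
Why: Standard acid chloride formation through the chloroiminium (Vilsmeier) reagent; no Lewis acid is present, so the electron-rich ring should not close onto the acyl group in a Friedel–Crafts reaction.

Step 4
Reactants: 7 3-(4-benzyloxy-3,5-dimethoxyphenyl)propanoyl chloride; 8 racemic 4-vinyl-1,3-dioxolan-2-one (vinylethylene carbonate)
Product: 11 (3R,4R)-3-[(4-benzyloxy-3,5-dimethoxyphenyl)methyl]-4-ethenyloxolan-2-one (trans), via aldoketene 9 (not isolated), via C3-epimeric vinyl lactone 10 (not isolated)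
Conditions: 7, polystyrene-bound BEMP, THF, −78 °C, cold filtration; filtrate added over 3 h to 8 (1.5 equiv), Pd2(dba)3·CHCl3 (2.5 mol%), BINOL-derived N,N-bis(1-phenylethyl)phosphoramidite (10 mol%; axis and both stereocentres of like configuration, the enantiomer that gives the 4R lactone), THF, −20 → 0 °C; then DBU (0.5 equiv), 50 °C
Reagents that add atoms: none
Why: Proposed new method: zerovalent palladium should ionise either enantiomer of 8 with loss of CO2 to a π-allylpalladium alkoxide, whose oxygen adds to the carbonyl carbon of ketene 9 (bond O1–C2), after which the tethered ester enolate alkylates the internal allyl terminus through its α-carbon (bond C3–C4) and releases the catalyst. The closest known reactions are the palladium-catalysed decarboxylative (3+2) cycloadditions of vinylethylene carbonates with aldehydes, imines, isocyanates and Michael acceptors, and the capture of ketenes by the zwitterions from vinyl benzoxazinanones in (4+2) and from vinylethylene carbonates in (5+2) annulations. The lactone closes by 5-exo-trig attack of enolate carbon C3 on C4, the palladium-bound allyl bond lying outside the new ring; this is an enolendo closure and the geometrically demanding element of the step. C4 is set by the chiral phosphoramidite on palladium during C–C bond formation, π–σ–π interchange of the allyl complexes being faster than closure so that racemic 8 converges on one enantiomer, and C3 is brought to the more stable trans arrangement by the DBU added at the end, which cannot reach the non-acidic C4. The selectivity needed is C-alkylation at the internal carbon, against attack at the far terminus (the seven-membered lactone known for disubstituted ketenes) and against O-alkylation to a ketene acetal; the substrate supports it because the aldoketene gives an unhindered secondary enolate carbon, the internal allyl carbon of unsubstituted 8 is secondary, the single carbon C5 between O1 and the allyl unit holds C3 next to C4, and phosphoramidite–palladium allyl complexes send tethered nucleophiles to the branched position. The ketene is made beforehand, free of acid chloride, amine and ammonium salt, and is fed slowly, so that the enolate is not protonated, the alkoxide is not simply acylated and 9 does not dimerise.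

Step 5
Reactants: 11 (3R,4R)-3-[(4-benzyloxy-3,5-dimethoxyphenyl)methyl]-4-ethenyloxolan-2-one
Product: 13 (3R,4S)-3-[(4-benzyloxy-3,5-dimethoxyphenyl)methyl]-4-(hydroxymethyl)oxolan-2-one, via lactone aldehyde 12 (not isolated)
Conditions: O3, CH2Cl2/MeOH (4:1), Sudan Red 7B (trace), −78 °C; then NaBH4, −78 → 0 °C; AcOH quench
Reagents that add atoms: ozone, [O-][O+]=O
Why: Ozonolysis with reductive work-up: the terminal alkene should react far faster with ozone than the alkoxyarenes (the dye marks the end point) and borohydride reduces the peroxidic intermediates and aldehyde 12 as it is unmasked, so C4 has no time to epimerise; no stereocentre is touched, the C4 descriptor changing from R to S only through the priority rules.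

Step 6
Reactants: 13 (3R,4S)-3-[(4-benzyloxy-3,5-dimethoxyphenyl)methyl]-4-(hydroxymethyl)oxolan-2-one
Product: 14 (3R,4R)-3-[(4-benzyloxy-3,5-dimethoxyphenyl)methyl]-4-(bromomethyl)oxolan-2-one
Conditions: CBr4, PPh3, CH2Cl2, 0 °C → rt
Reagents that add atoms: carbon tetrabromide, BrC(Br)(Br)Br
Why: Appel bromination: SN2 displacement of the alkoxyphosphonium ion at the primary carbon under neutral conditions, which avoids acyl migration and leaves C3 and C4 alone.

Step 7
Reactants: 14 (3R,4R)-3-[(4-benzyloxy-3,5-dimethoxyphenyl)methyl]-4-(bromomethyl)oxolan-2-one; 15 4-bromo-1,2-dimethoxybenzene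
Product: 16 (3R,4R)-3-[(4-benzyloxy-3,5-dimethoxyphenyl)methyl]-4-[(3,4-dimethoxyphenyl)methyl]oxolan-2-one
Conditions: NiI2 (10 mol%), 4,4'-di-tert-butyl-2,2'-bipyridine (10 mol%), NaI (25 mol%), pyridine (10 mol%), Zn dust (2 equiv), DMPU, 60 °C
Reagents that add atoms: none
Why: Nickel-catalysed reductive cross-electrophile coupling of a primary alkyl bromide with an aryl bromide: the arylnickel species from oxidative addition captures the primary alkyl radical and reductive elimination forms the CH2–aryl bond, a process that tolerates lactones and benzyl ethers and leaves both ring stereocentres, which are not at the radical site, untouched.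

Step 8
Reactants: 16 (3R,4R)-3-[(4-benzyloxy-3,5-dimethoxyphenyl)methyl]-4-[(3,4-dimethoxyphenyl)methyl]oxolan-2-one
Product: 17 (3R,4R)-4-[(3,4-dimethoxyphenyl)methyl]-3-[(4-hydroxy-3,5-dimethoxyphenyl)methyl]oxolan-2-one (CNP0280366.1)
Conditions: H2 (1 atm), Pd/C, EtOAc/EtOH, rt
Reagents that add atoms: none
Why: Catalytic hydrogenolysis of the aryl benzyl ether; the lactone, the methyl ethers and the benzylic C–C bonds are inert and no stereocentre is involved.

**Compound list**

1 | syringaldehyde (4-hydroxy-3,5-dimethoxybenzaldehyde) | COc1cc(C=O)cc(OC)c1O | starting material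
2 | 4-benzyloxy-3,5-dimethoxybenzaldehyde | COc1cc(C=O)cc(OC)c1OCc1ccccc1 | intermediate
3 | Meldrum's acid (2,2-dimethyl-1,3-dioxane-4,6-dione) | CC1(C)OC(=O)CC(=O)O1 | starting material
4 | 5-(4-benzyloxy-3,5-dimethoxybenzylidene)-2,2-dimethyl-1,3-dioxane-4,6-dione | COc1cc(C=C2C(=O)OC(C)(C)OC2=O)cc(OC)c1OCc1ccccc1 | intermediate (not isolated)
5 | 5-(4-benzyloxy-3,5-dimethoxybenzyl)-2,2-dimethyl-1,3-dioxane-4,6-dione | COc1cc(CC2C(=O)OC(C)(C)OC2=O)cc(OC)c1OCc1ccccc1 | intermediate (not isolated)
6 | 3-(4-benzyloxy-3,5-dimethoxyphenyl)propanoic acid | COc1cc(CCC(=O)O)cc(OC)c1OCc1ccccc1 | intermediate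
7 | 3-(4-benzyloxy-3,5-dimethoxyphenyl)propanoyl chloride | COc1cc(CCC(=O)Cl)cc(OC)c1OCc1ccccc1 | intermediate
8 | racemic 4-vinyl-1,3-dioxolan-2-one (vinylethylene carbonate) | C=CC1COC(=O)O1 | starting material
9 | 3-(4-benzyloxy-3,5-dimethoxyphenyl)prop-1-en-1-one (the aldoketene) | COc1cc(CC=C=O)cc(OC)c1OCc1ccccc1 | intermediate (not isolated)
10 | (4R)-3-[(4-benzyloxy-3,5-dimethoxyphenyl)methyl]-4-ethenyloxolan-2-one, C3 not yet defined | C=C[C@H]1COC(=O)C1Cc1cc(OC)c(OCc2ccccc2)c(OC)c1 | intermediate (not isolated)
11 | (3R,4R)-3-[(4-benzyloxy-3,5-dimethoxyphenyl)methyl]-4-ethenyloxolan-2-one | C=C[C@H]1COC(=O)[C@@H]1Cc1cc(OC)c(OCc2ccccc2)c(OC)c1 | intermediate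
12 | (3R,4R)-4-[(4-benzyloxy-3,5-dimethoxyphenyl)methyl]-5-oxooxolane-3-carbaldehyde | O=C[C@H]1COC(=O)[C@@H]1Cc1cc(OC)c(OCc2ccccc2)c(OC)c1 | intermediate (not isolated)
13 | (3R,4S)-3-[(4-benzyloxy-3,5-dimethoxyphenyl)methyl]-4-(hydroxymethyl)oxolan-2-one | OC[C@H]1COC(=O)[C@@H]1Cc1cc(OC)c(OCc2ccccc2)c(OC)c1 | intermediate
14 | (3R,4R)-3-[(4-benzyloxy-3,5-dimethoxyphenyl)methyl]-4-(bromomethyl)oxolan-2-one | BrC[C@H]1COC(=O)[C@@H]1Cc1cc(OC)c(OCc2ccccc2)c(OC)c1 | intermediate
15 | 4-bromo-1,2-dimethoxybenzene | COc1ccc(Br)cc1OC | starting material
16 | (3R,4R)-3-[(4-benzyloxy-3,5-dimethoxyphenyl)methyl]-4-[(3,4-dimethoxyphenyl)methyl]oxolan-2-one | COc1ccc(C[C@H]2COC(=O)[C@@H]2Cc2cc(OC)c(OCc3ccccc3)c(OC)c2)cc1OC | intermediate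
17 | (3R,4R)-4-[(3,4-dimethoxyphenyl)methyl]-3-[(4-hydroxy-3,5-dimethoxyphenyl)methyl]oxolan-2-one | COc1ccc(C[C@H]2COC(=O)[C@@H]2Cc2cc(OC)c(O)c(OC)c2)cc1OC | target

**Step count and risk**

Total step count: 8. Longest linear sequence: 8 steps (1 to 17).

Steps most likely to fail:

1. Step 4 (proposed new method). The ring may close at the wrong site: the enolate carbon may attack the far allyl terminus to give a seven-membered ring, or the enolate oxygen may attack instead, because the five-ring C-alkylation is an enolendo closure. The enolate may also be lost by protonation, the ketene may dimerise, or the ligand may induce poorly at C4. The fallback uses known chemistry and sets out from aldehyde 2 and carbonate 8. A Wittig reaction of 2 with (triphenylphosphoranylidene)acetaldehyde (toluene, 80 °C) should give (E)-3-(4-benzyloxy-3,5-dimethoxyphenyl)prop-2-enal F1. F1 and racemic 8 are then joined by the known cooperative iridium/N-heterocyclic carbene (3+2) annulation of enals with vinylethylene carbonate ([Ir(cod)Cl]2, a chiral phosphoramidite–olefin ligand, a chiral triazolium precatalyst, amine base, THF). In that reaction the azolium enolate formed from the enal attacks the iridium allyl at its branched carbon intermolecularly (C3–C4 first), and the freed hydroxyl then lactonises onto the acyl azolium (O1–C2). The C–C bond is made before the ring exists, so the enolendo constraint does not arise. The ligand/carbene pairing is chosen for the trans (3R,4R) isomer, and the route is rejoined at 11.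

2. Step 7. Oxidative addition of the electron-rich aryl bromide may be slow, so that homocoupling or reduction of the alkyl bromide outruns the cross-coupling. The fallback sets out from bromide 14. Zinc insertion (Zn dust, LiCl, THF, 50 °C) should give the alkylzinc bromide F2 (both stereocentres as in 14). Negishi coupling of F2 with 15 (Pd(OAc)2, SPhos, THF, rt → 50 °C) returns to 16. This replaces the radical cross-electrophile manifold by a two-electron coupling of a preformed nucleophile.

3. Step 5. Ozone may attack the two electron-rich rings. C4 may epimerise while the aldehyde is exposed to borohydride and methoxide. The lactone acyl group may migrate to the new hydroxymethyl arm, which would invert the relative configuration at C4 because both arms on C4 are then CH2O groups. The fallback avoids ozone and the free hydroxymethyl lactone and sets out from 11. Cleavage with K2OsO4·2H2O (cat.), NaIO4 and 2,6-lutidine in dioxane/H2O should give aldehyde 12, taken on crude. Condensation with TsNHNH2 (MeOH, rt) gives the (E)-N-tosylhydrazone of 12, F3 (both stereocentres as in 12). Metal-free reductive coupling of F3 with 3,4-dimethoxyphenylboronic acid (K2CO3, dioxane, 110 °C) should give 16 directly, where the route is rejoined.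

Further compounds
F1 | step 4 | (E)-3-(4-benzyloxy-3,5-dimethoxyphenyl)prop-2-enal | COc1cc(/C=C/C=O)cc(OC)c1OCc1ccccc1
F2 | step 7 | alkylzinc bromide from 14, {[(3R,4R)-4-(4-benzyloxy-3,5-dimethoxybenzyl)-5-oxooxolan-3-yl]methyl}zinc bromide | Br[Zn]C[C@H]1COC(=O)[C@@H]1Cc1cc(OC)c(OCc2ccccc2)c(OC)c1
F3 | step 5 | (E)-N-tosylhydrazone of aldehyde 12 | Cc1ccc(cc1)S(=O)(=O)N/N=C/[C@H]1COC(=O)[C@@H]1Cc1cc(OC)c(OCc2ccccc2)c(OC)c1
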